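Ring B has oxygen on four adjacent carbons (C2'–C5'), its only hydrogen on C6' and its link to ring C on C1'. C2'–C5' with their oxygens map onto the four carbons of a squaric ester, and C6'–C1' onto a two-carbon alkene, so ring B can be made by expanding a cyclobutenone to an arene.
Retrosynthetic cuts, in order: the methyl mask on O5; the O-methyls at C2' and C5' (back to a hydroquinone); C1'–C2' (ring B opened to a dienylketene and refolded to a cyclobutenone); C2–C1' (cross-coupling); C5'–C6' (carbonyl addition); O1–C2 and C2–C3 of ring C.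
Forward: ring A is bought as 3,4,5-trimethoxyphenol, ring C closes by enaminone cyclisation, and C2 is then iodinated. Separately, dimethyl squarate takes up a stannylvinyllithium. A Stille coupling joins the halves, and ring B closes last on heating.
The nucleophile that attacks the squarate carries only tin, so no carbanion ever coexists with the electrophilic chromone.
Stereochemistry: the target has no stereocentre. The E alkene comes from (E)-1,2-bis(tributylstannyl)ethene and is retained. The carbinol carbon is racemic and becomes sp2 in the ring expansion.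

Key step: step 6

Assumption: TMP2Zn·2MgCl2·2LiCl (TMP = 2,2,6,6-tetramethylpiperidide) is used as the commercial THF solution, so its preparation is not counted as a step.

Step 1
Reactants: 1 3,4,5-trimethoxyphenol
Product: 2 1-(6-hydroxy-2,3,4-trimethoxyphenyl)ethan-1-one
Conditions: AcOH, BF3·OEt2, 85 °C; then H2O
Reagents that add atoms: acetic acid, CC(=O)O
Why: Friedel–Crafts C-acylation promoted by BF3 (O-acetylation, then a Fries-type shift) can only strike one of the two equivalent free positions ortho to the phenol, and chelation of the new ketone to the hydroxyl deactivates the ring against a second acylation.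

Step 2
Reactants: 2 1-(6-hydroxy-2,3,4-trimethoxyphenyl)ethan-1-one
Product: 4 5,6,7-trimethoxy-4H-chromen-4-one, via enaminone 3 (not isolated)
Conditions: DMF-DMA, toluene, 100 °C; evaporate; conc. HCl, CH2Cl2, 40 °C
Reagents that add atoms: N,N-dimethylformamide dimethyl acetal, COC(OC)N(C)C
Why: Condensation of the methyl ketone with the amide acetal gives the enaminone, and acid then triggers 6-endo-trig attack of the phenol on the β-carbon with loss of dimethylamine, which is the standard enaminone route to 2,3-unsubstituted chromones.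

Step 3
Reactants: 4 5,6,7-trimethoxy-4H-chromen-4-one
Product: 6 2-iodo-5,6,7-trimethoxy-4H-chromen-4-one, via diorganozinc 5 (not isolated)
Conditions: TMP2Zn·2MgCl2·2LiCl (0.6 equiv), THF, −30 °C; then I2, −30 °C to rt
Reagents that add atoms: iodine, [I][I]
Why: In this Lewis-acid-assisted zincation with a TMP-zinc base followed by iodolysis, MgCl2 held between the C4 carbonyl and the 5-methoxy oxygen makes the pyrylium-like C2–H the most acidic site and keeps the base away from C3, and the covalent C–Zn bond neither attacks the carbonyl nor opens ring C.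

Step 4
Reactants: 7 dimethyl squarate (3,4-dimethoxycyclobut-3-ene-1,2-dione); 8 (E)-1,2-bis(tributylstannyl)ethene
Product: 11 4-hydroxy-2,3-dimethoxy-4-[(E)-2-(tributylstannyl)ethenyl]cyclobut-2-en-1-one (racemic), via vinyllithium 9 (not isolated), via lithium alkoxide 10 (not isolated)
Conditions: 8, n-BuLi (1.0 equiv), THF, −78 °C; cannulate into 7, THF, −78 °C; sat. aq NH4Cl, −78 °C
Reagents that add atoms: none
Why: Tin–lithium exchange retains the E geometry and the alkenyllithium adds 1,2 to one of the two equivalent squarate carbonyls (the usual organolithium–squarate addition), the remaining carbonyl being a deactivated vinylogous ester once the alkoxide has formed; the new carbinol centre is racemic and is erased in step 6.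

Step 5
Reactants: 6 2-iodo-5,6,7-trimethoxy-4H-chromen-4-one; 11 4-hydroxy-2,3-dimethoxy-4-[(E)-2-(tributylstannyl)ethenyl]cyclobut-2-en-1-one
Product: 12 4-hydroxy-2,3-dimethoxy-4-[(E)-2-(5,6,7-trimethoxy-4-oxo-4H-chromen-2-yl)ethenyl]cyclobut-2-en-1-one (racemic)
Conditions: Pd2(dba)3 (2.5 mol %), AsPh3 (20 mol %), DMF, rt, dark
Reagents that add atoms: none
Why: In this Stille coupling the β-iodoenone-type C2–I bond adds to zerovalent palladium at room temperature, the weakly bound AsPh3 speeds transmetalation, the alkene geometry is retained, and the neutral, base-free, unheated medium leaves the tertiary cyclobutenol closed.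

Step 6
Reactants: 12 4-hydroxy-2,3-dimethoxy-4-[(E)-2-(5,6,7-trimethoxy-4-oxo-4H-chromen-2-yl)ethenyl]cyclobut-2-en-1-one
Product: 15 2-(2,5-dihydroxy-3,4-dimethoxyphenyl)-5,6,7-trimethoxy-4H-chromen-4-one, via dienylketene 13 (not isolated), via cyclohexadienone 14 (not isolated)
Conditions: toluene (0.02 M, degassed), 110 °C, Ar; concentrate under Ar and use directly
Reagents that add atoms: none
Why: Heat breaks the C1–C4 bond of the cyclobutenone in a conrotatory 4π electrocyclic opening to dienylketene 13, whose ketene carbon (future C2') bonds to the chromonyl-bearing alkene carbon (future C1') in a disrotatory 6π electrocyclisation to cyclohexadienone 14, and a proton shift aromatises 14 to hydroquinone 15. This is the Moore-type thermal ring expansion of squarate-derived 4-alkenyl-4-hydroxycyclobutenones, an established benzannulation. Ring B, the only ring formed, closes as a six-membered carbocycle in the 6π electrocyclic mode, and all six of its atoms (four squarate carbons, two alkene carbons) belong to the reacting π system. No stereocentre results, because the racemic carbinol carbon becomes sp2 C5' and the transient sp3 carbon of 14 is lost on enolisation. The selectivity needed is torquoselectivity in the opening, secured by the donor 4-hydroxy group, which rotates outward and so turns the alkenyl arm inward next to the ketene; only the alkene terminus can reach the ketene carbon, which fixes the lone hydrogen at C6'. High dilution and exclusion of air should suppress ketene oligomerisation and oxidation to the quinone.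

Step 7
Reactants: 15 2-(2,5-dihydroxy-3,4-dimethoxyphenyl)-5,6,7-trimethoxy-4H-chromen-4-one
Product: 16 5,6,7-trimethoxy-2-(2,3,4,5-tetramethoxyphenyl)-4H-chromen-4-one
Conditions: Me2SO4, K2CO3, acetone, reflux, Ar
Reagents that add atoms: dimethyl sulfate, COS(=O)(=O)OC
Why: Williamson-type O-methylation of the two phenoxides under argon removes the oxidisable hydroquinone at once, and nothing else in 15 bears an acidic hydrogen.

Step 8
Reactants: 16 5,6,7-trimethoxy-2-(2,3,4,5-tetramethoxyphenyl)-4H-chromen-4-one
Product: 18 5-hydroxy-6,7-dimethoxy-2-(2,3,4,5-tetramethoxyphenyl)-4H-chromen-4-one (agecorynin F), via dichloroboryl ether 17 (not isolated)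
Conditions: BCl3 (1.2 equiv), CH2Cl2, −78 to 0 °C; then H2O
Reagents that add atoms: none
Why: In this chelation-directed aryl methyl ether cleavage, BCl3 binds between the C4 carbonyl and the peri 5-methoxy oxygen, so chloride removes only that methyl group at low temperature, because the six other ethers cannot form such a six-membered chelate.

Compound list
1 | 3,4,5-trimethoxyphenol | COc1cc(O)cc(OC)c1OC | starting material
2 | 1-(6-hydroxy-2,3,4-trimethoxyphenyl)ethan-1-one | CC(=O)c1c(O)cc(OC)c(OC)c1OC | intermediate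
3 | (E)-3-(dimethylamino)-1-(6-hydroxy-2,3,4-trimethoxyphenyl)prop-2-en-1-one | CN(C)/C=C/C(=O)c1c(O)cc(OC)c(OC)c1OC | intermediate
4 | 5,6,7-trimethoxy-4H-chromen-4-one | COc1cc2occc(=O)c2c(OC)c1OC | intermediate
5 | bis(5,6,7-trimethoxy-4-oxo-4H-chromen-2-yl)zinc | COc1cc2oc([Zn]c3cc(=O)c4c(OC)c(OC)c(OC)cc4o3)cc(=O)c2c(OC)c1OC | intermediate
6 | 2-iodo-5,6,7-trimethoxy-4H-chromen-4-one | COc1cc2oc(I)cc(=O)c2c(OC)c1OC | intermediate
7 | dimethyl squarate (3,4-dimethoxycyclobut-3-ene-1,2-dione) | COC1=C(OC)C(=O)C1=O | starting material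
8 | (E)-1,2-bis(tributylstannyl)ethene | CCCC[Sn](CCCC)(CCCC)/C=C/[Sn](CCCC)(CCCC)CCCC | starting material
9 | (E)-2-(tributylstannyl)ethenyllithium | [Li]/C=C/[Sn](CCCC)(CCCC)CCCC | intermediate
10 | lithium 2,3-dimethoxy-4-oxo-1-[(E)-2-(tributylstannyl)ethenyl]cyclobut-2-en-1-olate (racemic) | COC1=C(OC)C([O-])(/C=C/[Sn](CCCC)(CCCC)CCCC)C1=O.[Li+] | intermediate
11 | 4-hydroxy-2,3-dimethoxy-4-[(E)-2-(tributylstannyl)ethenyl]cyclobut-2-en-1-one (racemic) | COC1=C(OC)C(O)(/C=C/[Sn](CCCC)(CCCC)CCCC)C1=O | intermediate
12 | 4-hydroxy-2,3-dimethoxy-4-[(E)-2-(5,6,7-trimethoxy-4-oxo-4H-chromen-2-yl)ethenyl]cyclobut-2-en-1-one (racemic) | COC1=C(OC)C(O)(/C=C/c2cc(=O)c3c(OC)c(OC)c(OC)cc3o2)C1=O | intermediate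
13 | (3Z,5E)-4-hydroxy-2,3-dimethoxy-6-(5,6,7-trimethoxy-4-oxo-4H-chromen-2-yl)hexa-1,3,5-trien-1-one | O=C=C(OC)/C(OC)=C(O)\C=C\c1cc(=O)c2c(OC)c(OC)c(OC)cc2o1 | intermediate
14 | 4-hydroxy-2,3-dimethoxy-6-(5,6,7-trimethoxy-4-oxo-4H-chromen-2-yl)cyclohexa-2,4-dien-1-one (racemic) | O=C1C(OC)=C(OC)C(O)=CC1c1cc(=O)c2c(OC)c(OC)c(OC)cc2o1 | intermediate
15 | 2-(2,5-dihydroxy-3,4-dimethoxyphenyl)-5,6,7-trimethoxy-4H-chromen-4-one | COc1c(O)cc(-c2cc(=O)c3c(OC)c(OC)c(OC)cc3o2)c(O)c1OC | intermediate
16 | 5,6,7-trimethoxy-2-(2,3,4,5-tetramethoxyphenyl)-4H-chromen-4-one | COc1cc(-c2cc(=O)c3c(OC)c(OC)c(OC)cc3o2)c(OC)c(OC)c1OC | intermediate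
17 | 5-(dichloroboryloxy)-6,7-dimethoxy-2-(2,3,4,5-tetramethoxyphenyl)-4H-chromen-4-one | COc1cc(-c2cc(=O)c3c(OB(Cl)Cl)c(OC)c(OC)cc3o2)c(OC)c(OC)c1OC | intermediate
18 | 5-hydroxy-6,7-dimethoxy-2-(2,3,4,5-tetramethoxyphenyl)-4H-chromen-4-one (agecorynin F) | COc1cc(-c2cc(=O)c3c(O)c(OC)c(OC)cc3o2)c(OC)c(OC)c1OC | target

Total step count: 8
Longest linear sequence: 7 (steps 1, 2, 3, 5, 6, 7, 8). Step 4 is a one-step side branch.

Steps most likely to fail

Step 3. Metalation may occur at C3 (directed by the carbonyl) or at C8 (between two oxygens) instead of C2, or the metalated pyranone ring may open.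
- The fallback sets out from 2 and returns at 12. It installs the C2 leaving group during ring closure, so no C–H metalation is needed.
- Ketone 2 is condensed with CS2 (KOt-Bu, THF, rt) to give 4-hydroxy-5,6,7-trimethoxy-2H-chromene-2-thione F1.
- S-Methylation (MeI, K2CO3, acetone) gives 5,6,7-trimethoxy-2-(methylsulfanyl)-4H-chromen-4-one F2.
- F2 is joined to stannane 11 by a thioether–stannane cross-coupling of the Liebeskind–Srogl type (Pd(PPh3)4, CuBr·SMe2, THF, 45 °C) to give 12.

Step 6. The electron-poor chromonyl alkene may slow the six-electron closure, so that the ketene is lost by lactonisation onto the hydroxyl or by oligomerisation, and the hydroquinone may oxidise at the reaction temperature.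
- The fallback sets out from 7, uses 6 and returns at 16. It runs the same ring expansion on the parent vinyl carbinol and attaches ring B to C2 afterwards.
- CH2=CHMgBr adds to 7 (THF, −78 °C) to give 4-ethenyl-4-hydroxy-2,3-dimethoxycyclobut-2-en-1-one F3.
- Heating F3 in toluene gives 2,3-dimethoxybenzene-1,4-diol F4.
- Methylation (Me2SO4, K2CO3, acetone) gives 1,2,3,4-tetramethoxybenzene F5.
- Directed ortho-lithiation (n-BuLi, TMEDA, THF, 0 °C) gives (2,3,4,5-tetramethoxyphenyl)lithium F6.
- ZnCl2 converts F6 into chloro(2,3,4,5-tetramethoxyphenyl)zinc F7.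
- Negishi coupling of F7 with iodide 6 (Pd(PPh3)4, THF, rt) gives 16.

Step 5. Protodestannylation of the allylic-alcohol stannane, homocoupling, or metal-induced opening of the strained carbinol may outrun the cross-coupling.
- The fallback sets out from 6 and 8 and returns at 12. It reverses the order in which the two bonds to the alkene are made.
- Stille mono-coupling of 6 with an excess of 8 gives 5,6,7-trimethoxy-2-[(E)-2-(tributylstannyl)ethenyl]-4H-chromen-4-one F8.
- Iododestannylation (I2, CH2Cl2, 0 °C) gives 2-[(E)-2-iodoethenyl]-5,6,7-trimethoxy-4H-chromen-4-one F9.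
- Iodine–magnesium exchange (i-PrMgCl·LiCl, THF, −78 °C) gives chloro[(E)-2-(5,6,7-trimethoxy-4-oxo-4H-chromen-2-yl)ethenyl]magnesium F10.
- F10 is added to 7 at −78 °C and quenched with aq NH4Cl to give 12.

Further compounds
F1 | step 3 | 4-hydroxy-5,6,7-trimethoxy-2H-chromene-2-thione | COc1cc2oc(=S)cc(O)c2c(OC)c1OC
F2 | step 3 | 5,6,7-trimethoxy-2-(methylsulfanyl)-4H-chromen-4-one | COc1cc2oc(SC)cc(=O)c2c(OC)c1OC
F3 | step 6 | 4-ethenyl-4-hydroxy-2,3-dimethoxycyclobut-2-en-1-one (racemic) | COC1=C(OC)C(O)(C=C)C1=O
F4 | step 6 | 2,3-dimethoxybenzene-1,4-diol | COc1c(O)ccc(O)c1OC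
F5 | step 6 | 1,2,3,4-tetramethoxybenzene | COc1ccc(OC)c(OC)c1OC
F6 | step 6 | (2,3,4,5-tetramethoxyphenyl)lithium | [Li]c1cc(OC)c(OC)c(OC)c1OC
F7 | step 6 | chloro(2,3,4,5-tetramethoxyphenyl)zinc | Cl[Zn]c1cc(OC)c(OC)c(OC)c1OC
F8 | step 5 | 5,6,7-trimethoxy-2-[(E)-2-(tributylstannyl)ethenyl]-4H-chromen-4-one | COc1cc2oc(/C=C/[Sn](CCCC)(CCCC)CCCC)cc(=O)c2c(OC)c1OC
F9 | step 5 | 2-[(E)-2-iodoethenyl]-5,6,7-trimethoxy-4H-chromen-4-one | COc1cc2oc(/C=C/I)cc(=O)c2c(OC)c1OC
F10 | step 5 | chloro[(E)-2-(5,6,7-trimethoxy-4-oxo-4H-chromen-2-yl)ethenyl]magnesium | COc1cc2oc(/C=C/[Mg]Cl)cc(=O)c2c(OC)c1OC
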